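**Retrosynthetic overview**
- The ester C6–O comes from acylation of the allylic 4,6-diol 16, and the C6 carbinol from O4-directed reduction of hydroxy enone 15.
- The strategy rests on the trans C1–C5 ring-fusion bond of the cyclopentane, which sits next to the oxygenated C6 of the seven-membered ring. This is the retron of a 1,2-shift of C1 from C6 to C5 in a cis-decalin (6/6 to 5/7), run as the semipinacol rearrangement of C5 mesylate 14.
- Mesylate 14 comes from the all-cis 4,5,6-triol 13, made by hydroxyl-directed osmylation of dienol 11 and mesylation of the only secondary hydroxyl.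
- Dienol 11 comes from linear dienone 9 by isopropylcerium 1,2-addition; 9 comes from octalenone 8 by chloranil dehydrogenation.
- Ring order: the cyclohexane of 2,5-dimethylcyclohexanone, then the second six-membered ring by auxiliary-controlled Robinson annulation (sets C1), then both rings reshaped to cyclopentane and cycloheptene in one step.

Key step: step 8

Numbering used throughout: C1 (quaternary C–CH3), C2, C3, C4 (isopropyl carbinol), C5 (fusion CH), C6 (ester carbon), C7=C8(CH3), C9, C10. The decalin intermediates keep these numbers; in them C1 is bonded to C6 instead of C5.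

Assumption: commercial 2,5-dimethylcyclohexanone is the racemic cis/trans mixture; its methyl-bearing C5 becomes sp2 in step 4, so it is carried as an epimer mixture until then and only the quaternary centre set in step 2 matters.

**Step 1**
Reactants: 1 2,5-dimethylcyclohexan-1-one; 2 (R)-1-phenylethylamine
Product: 3 N-[(1R)-1-phenylethyl]-2,5-dimethylcyclohexan-1-imine (diastereomer mixture)
Conditions: TsOH (cat.), toluene, reflux, Dean–Stark
Reagents that add atoms: none
Why: Ketone–primary amine condensation with azeotropic removal of water gives the ketimine, which equilibrates with the more substituted secondary enamine needed in step 2; no stereocentre of the target is fixed here.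

**Step 2**
Reactants: 3 ketimine; 4 but-3-en-2-one
Product: 6 (2S)-2,5-dimethyl-2-(3-oxobutyl)cyclohexan-1-one (C5 epimer mixture), via Michael adduct imine 5 (not isolated)
Conditions: THF, rt, N2; then 20% aq. AcOH, rt
Reagents that add atoms: water, O
Why: Chiral-imine Michael addition: the more substituted secondary enamine tautomer adds to the enone through a compact aza-ene-like transition state with internal N–H transfer, and the (R)-phenylethyl group directs the chain to the face that gives the (S) quaternary centre (mirror image of the well-established (S)-amine to (R)-product pairing); reagent control is expected to outweigh the remote ring methyl, and aqueous acid then hydrolyses the imine.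

**Step 3**
Reactants: 6 diketone
Product: 8 (4aS)-4a,7-dimethyl-4,4a,5,6,7,8-hexahydronaphthalen-2(3H)-one (C7 epimer mixture), via aldol ketol 7 (not isolated)
Conditions: NaOMe (cat.), MeOH, 60 °C
Reagents that add atoms: none
Why: Second stage of the Robinson annulation: intramolecular aldol addition of the methyl ketone enolate to the ring carbonyl followed by E1cB dehydration gives the octalenone, and the quaternary centre cannot epimerise.

**Step 4**
Reactants: 8 octalenone
Product: 9 (4aS)-4a,7-dimethyl-4,4a,5,6-tetrahydronaphthalen-2(3H)-one (linear dienone: C4=O, C5=C6, C7=C8)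
Conditions: chloranil, t-BuOH, reflux
Reagents that add atoms: none
Why: Quinone dehydrogenation through the dienol with hydride abstraction from the tertiary allylic C8–H gives the linearly conjugated dienone, as in the conversion of steroidal 4-en-3-ones into 4,6-dien-3-ones, and both C8 epimers converge on one compound.

**Step 5**
Reactants: 9 dienone; 10 isopropylmagnesium chloride
Product: 11 (2R,4aS)-4a,7-dimethyl-2-(propan-2-yl)-2,3,4,4a,5,6-hexahydronaphthalen-2-ol (dienol; C4–OH syn to the C1 methyl)
Conditions: anhydrous CeCl3, THF, −78 to 0 °C; sat. aq. NH4Cl work-up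
Reagents that add atoms: none
Why: Organocerium 1,2-addition, whose low basicity suppresses enolisation, β-hydride reduction and conjugate addition; axial attack on the half-chair enone from the face anti to the pseudoaxial angular methyl should place isopropyl anti and hydroxyl syn to that methyl (C4 = R), as in α-face additions to steroidal 4-en-3-ones, and any C4 epimer is a diastereomer removable by chromatography.

**Step 6**
Reactants: 11 dienol
Product: 13 (1S,4R,5S,6R)-4-isopropyl-1,8-dimethyl-cis-decal-7-ene-4,5,6-triol (three hydroxyls and the C1 methyl on one face), via osmate ester 12 (not isolated)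
Conditions: OsO4 (1.0 equiv), TMEDA, CH2Cl2, −78 °C; then aq. Na2SO3, THF, reflux
Reagents that add atoms: osmium tetroxide, O=[Os](=O)(=O)=O
Why: Hydroxyl-directed dihydroxylation: the OsO4–TMEDA complex is hydrogen-bonded by the C4 hydroxyl and delivered to the proximal C5=C6 bond on the hydroxyl face (the same override of the angular-methyl bias seen in β-face epoxidation of 3β-hydroxy-Δ4-steroids), which sets C5 and C6 and gives the cis-decalin; the distal C7=C8 bond has no directing contact, and sulfite cleaves the chelated osmate without acid so the tertiary allylic alcohol survives.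

**Step 7**
Reactants: 13 triol
Product: 14 C5 methanesulfonate of 13 ((1S,4R,5S,6R)-4,6-dihydroxy-4-isopropyl-1,8-dimethyl-cis-decal-7-en-5-yl mesylate)
Conditions: MsCl (1.2 equiv), Et3N, CH2Cl2, −20 to 0 °C; used cold without delay
Reagents that add atoms: methanesulfonyl chloride, CS(=O)(=O)Cl
Why: Sulfonylation through sulfene is much faster at the single secondary (equatorial) hydroxyl than at the two tertiary ones, and it leaves every stereocentre untouched.

**Step 8**
Reactants: 14 hydroxy mesylate
Product: 15 (1S,4R,5R)-4-hydroxydauc-7-en-6-one
Conditions: KOt-Bu (1.05 equiv), THF/t-BuOH, −20 to 0 °C; pH 7 phosphate buffer quench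
Reagents that add atoms: none
Why: tert-Butoxide converts the C6 hydroxyl into its alkoxide, whose lone pair pushes the C6–C1 bond onto C5 while mesylate leaves from the opposite side, a concerted anionic semipinacol (pinacol-type) 1,2-shift of the kind long used to turn decalin-1,2-diol monosulfonates into hydroazulenones. No ring is closed end to end: the new C1–C5 bond contracts the six-membered ring C1–C6 to the cyclopentane C1–C5 in a three-centre suprafacial shift, and the same event inserts C5 between C6 and C1 so that the cyclohexene grows into the cycloheptenone. C5 is the only new stereocentre and is set by inversion, fixed by the antiperiplanar alignment of the equatorial C5–OMs bond with the C6–C1 bond in the chair/half-chair cis-decalin conformer that keeps isopropyl equatorial; C1 migrates with retention, so H5 ends anti to the C1 methyl (trans fusion) and C4 is untouched. The step needs migration of C1 (from C6) to beat migration of C3 (from C4, also antiperiplanar): the quaternary migrating carbon has the higher migratory aptitude and the C6 carbonyl forms next to C7=C8, while epoxide formation is excluded because both flanking hydroxyls are cis to the leaving group and E2 elimination is impossible because C4 and C6 carry no hydrogen. Only a slight excess of base, low temperature and a buffered quench are used so that the β-hydroxy ketone is not exposed to retro-aldol cleavage or C5 epimerisation.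

**Step 9**
Reactants: 15 hydroxy enone
Product: 16 (1S,4R,5S,6S)-dauc-7-ene-4,6-diol
Conditions: Me4NBH(OAc)3, MeCN/AcOH 1:1, −30 to −20 °C
Reagents that add atoms: none
Why: Evans–Saksena hydroxyl-directed reduction: the C4 hydroxyl exchanges onto boron and delivers hydride intramolecularly to the C6 carbonyl carbon on the O4 side, which should give the 1,3-anti diol with O6 anti to O4 and to the C1 methyl (6S), while the weakly hydridic reagent reduces neither the enone double bond nor the carbonyl by the external pathway.

**Step 10**
Reactants: 16 diol; 17 4-methoxybenzoyl chloride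
Product: 18 (1S,4R,5S,6S)-4-hydroxydauc-7-en-6-yl 4-methoxybenzoate (target, CNP0327211.1)
Conditions: pyridine, DMAP (cat.), CH2Cl2, 0 °C to rt
Reagents that add atoms: none
Why: DMAP-catalysed acylation takes place at the secondary allylic hydroxyl only, because the tertiary C4 hydroxyl is too hindered, and no stereocentre is involved.

**Compound list**
1 | 2,5-dimethylcyclohexan-1-one (racemic cis/trans mixture) | CC1CCC(C)C(=O)C1 | starting material
2 | (R)-1-phenylethylamine | C[C@@H](N)c1ccccc1 | starting material
3 | N-[(1R)-1-phenylethyl]-2,5-dimethylcyclohexan-1-imine | CC1CCC(C)C(=N[C@H](C)c2ccccc2)C1 | intermediate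
4 | but-3-en-2-one (methyl vinyl ketone) | CC(=O)C=C | starting material
5 | Michael adduct imine, (2S)-2,5-dimethyl-2-(3-oxobutyl)-N-[(1R)-1-phenylethyl]cyclohexan-1-imine | CC(=O)CC[C@]1(C)CCC(C)CC1=N[C@H](C)c1ccccc1 | intermediate
6 | (2S)-2,5-dimethyl-2-(3-oxobutyl)cyclohexan-1-one (C5 epimer mixture) | CC(=O)CC[C@]1(C)CCC(C)CC1=O | intermediate
7 | aldol ketol, (4aS)-8a-hydroxy-4a,7-dimethyloctahydronaphthalen-2(1H)-one (carbinol and C7 configurations mixed) | CC1CC[C@@]2(C)CCC(=O)CC2(O)C1 | intermediate
8 | (4aS)-4a,7-dimethyl-4,4a,5,6,7,8-hexahydronaphthalen-2(3H)-one (C7 epimer mixture) | CC1CC2=CC(=O)CC[C@]2(C)CC1 | intermediate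
9 | (4aS)-4a,7-dimethyl-4,4a,5,6-tetrahydronaphthalen-2(3H)-one | CC1=CC2=CC(=O)CC[C@]2(C)CC1 | intermediate
10 | isopropylmagnesium chloride | CC(C)[Mg]Cl | starting material
11 | (2R,4aS)-4a,7-dimethyl-2-(propan-2-yl)-2,3,4,4a,5,6-hexahydronaphthalen-2-ol | CC1=CC2=C[C@](O)(C(C)C)CC[C@]2(C)CC1 | intermediate
12 | cyclic O5,O6-osmate(VI) ester of 13, TMEDA complex | CC1=C[C@]23O[Os-2]4(=O)(=O)(O[C@H]2[C@](O)(C(C)C)CC[C@]3(C)CC1)[N+](C)(C)CC[N+]4(C)C | intermediate
13 | (1S,4R,5S,6R)-4-isopropyl-1,8-dimethyl-cis-decal-7-ene-4,5,6-triol (route numbering, all-cis) | CC1=C[C@]2(O)[C@@H](O)[C@](O)(C(C)C)CC[C@]2(C)CC1 | intermediate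
14 | C5 methanesulfonate of 13 | CC1=C[C@]2(O)[C@@H](OS(C)(=O)=O)[C@](O)(C(C)C)CC[C@]2(C)CC1 | intermediate
15 | (1S,4R,5R)-4-hydroxydauc-7-en-6-one | CC1=CC(=O)[C@H]2[C@](O)(C(C)C)CC[C@]2(C)CC1 | intermediate
16 | (1S,4R,5S,6S)-dauc-7-ene-4,6-diol | O[C@H]1C=C(C)CC[C@@]2(C)CC[C@@](O)(C(C)C)[C@H]12 | intermediate
17 | 4-methoxybenzoyl chloride | COc1ccc(C(=O)Cl)cc1 | starting material
18 | (1S,4R,5S,6S)-4-hydroxydauc-7-en-6-yl 4-methoxybenzoate | COc1ccc(C(=O)O[C@H]2C=C(C)CC[C@@]3(C)CC[C@@](O)(C(C)C)[C@H]23)cc1 | target

**Step count**
Total steps: 10. Longest linear sequence: 10 (steps 1 to 10, from 1).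

**Steps most likely to fail**

1. Step 8 (key step). The O4 alkoxide may drive migration of the C4–C3 bond instead (ring contraction to an isobutyryl hydrindane), or the β-hydroxy ketone may undergo retro-aldol opening or C5 epimerisation while base is present. Fallback: block O4 before the shift. The fallback sets out from dienol 11. Osmylation as in step 6 is stopped at osmate ester 12, which is isolated; its only free hydroxyl is silylated (TESOTf, 2,6-lutidine, CH2Cl2, −78 °C) to the O4-triethylsilyl osmate ester F1. Sulfite cleavage gives the 4-O-triethylsilyl 5,6-diol F2, and MsCl/Et3N gives its C5 mesylate F3. With KOt-Bu only the O6 alkoxide can push, and the product, 4-triethylsilyloxydauc-7-en-6-one F4, cannot undergo retro-aldol cleavage. HF·pyridine in THF removes the silyl group, and the route is rejoined at 15.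

2. Step 6. Hydroxyl direction may be lost, so that osmylation occurs on the face anti to the angular methyl or at the distal C7=C8 bond, or the hindered osmate may resist cleavage. Fallback: an epoxide route with net retention, setting out from dienol 11. Vanadium-directed epoxidation (VO(acac)2, t-BuOOH, CH2Cl2) gives the syn 5,6-epoxy-4-ol F5, a vinyl epoxide on the hydroxyl face. Pd(0)-catalysed CO2 insertion (Pd2(dba)3, P(Oi-Pr)3, CO2, THF) ionises C6–O with inversion, and the carbonate formed on O5 recloses on the π-allyl with a second inversion. This gives the cis 5,6-cyclic carbonate F6. Methanolysis (K2CO3, MeOH) returns to the route at triol 13.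

3. Step 9. Hydride may arrive on the sterically open face of C6 (anti to the C1 methyl) instead of through O4, which would give the C6 epimer. Fallback: reduce under steric control and invert during esterification, setting out from 15. Luche reduction (NaBH4, CeCl3·7H2O, MeOH, −78 °C) is expected to give the 6-epi diol F7 (6R). Mitsunobu reaction with 4-methoxybenzoic acid (PPh3, DIAD, THF) forms the ester with inversion at C6, and the route is rejoined directly at target 18 without step 10.

**Further compounds**
F1 | step 8 | O4-triethylsilyl osmate ester (TMEDA complex) | CC1=C[C@]23O[Os-2]4(=O)(=O)(O[C@H]2[C@](O[Si](CC)(CC)CC)(C(C)C)CC[C@]3(C)CC1)[N+](C)(C)CC[N+]4(C)C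
F2 | step 8 | 4-O-triethylsilyl 5,6-diol | CC1=C[C@]2(O)[C@@H](O)[C@](O[Si](CC)(CC)CC)(C(C)C)CC[C@]2(C)CC1
F3 | step 8 | 4-O-triethylsilyl C5 mesylate | CC1=C[C@]2(O)[C@@H](OS(C)(=O)=O)[C@](O[Si](CC)(CC)CC)(C(C)C)CC[C@]2(C)CC1
F4 | step 8 | 4-triethylsilyloxydauc-7-en-6-one | CC1=CC(=O)[C@H]2[C@](O[Si](CC)(CC)CC)(C(C)C)CC[C@]2(C)CC1
F5 | step 6 | syn 5,6-epoxy-4-ol (vinyl epoxide) | CC1=C[C@]23O[C@H]2[C@](O)(C(C)C)CC[C@]3(C)CC1
F6 | step 6 | cis 5,6-cyclic carbonate | CC1=C[C@]23OC(=O)O[C@H]2[C@](O)(C(C)C)CC[C@]3(C)CC1
F7 | step 9 | 6-epi diol, (1S,4R,5S,6R)-dauc-7-ene-4,6-diol | O[C@@H]1C=C(C)CC[C@@]2(C)CC[C@@](O)(C(C)C)[C@H]12
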